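**Plan** (drimane numbering: C3 OAc, C4 CMe2, C5/C10 ring fusion, C6 ketone, C7=C8, C9–C11H2OAr)
Retrosynthetic cuts, in order: acetate; C11–OAr; C9–H and C11–O (back to a C9=C11 methylene); C6–C7 (ring B); C5–C10 (ring A); the lactone bond C6–O–C11; C8–C9; C10–CH3; C3–C4.
Enabling feature: the bond C5–C10 shared by rings A and B has the C6 carbonyl on one side and, on the other, the quaternary C10 whose neighbour C9 bears the oxygenated C11. Read backwards, C5=C6(OSi)–O–C11–C9=C10 is a complete ester-enolate Claisen array, and the ring A carbons C4–C3–C2–C1 already tie its two ends together.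
Forward: the chain C11–C9–C10–C1–C2–C3–C4–C5–C6 is built linearly from pent-4-yn-1-ol and closed to a ten-membered lactone. The lactone is contracted to ring A, and ring B is closed by acylating the diene terminus C7 with the C6 acid chloride.
Stereochemistry: C3 comes from a reagent-controlled reverse prenylation, C10 from C3 in the ring contraction, and C5 from equilibration of the 6-ketone to the trans-decalin.
C9 is set by hydroboration anti to the C10 methyl and not by enolisation, because a dienolate reaching C9 would expel the aryloxide.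

Key step: step 11

Assumption: the prenylborane carrying isopinocampheyl groups from (+)-α-pinene is taken to attack aldehydes with the same facial sense as the parent allylborane; drimane numbering is used for all intermediates.

Step 1
Reactants: 1 pent-4-yn-1-ol
Product: 2 pent-4-ynal
Conditions: (COCl)2, DMSO, CH2Cl2, −78 °C; Et3N, −78 °C → rt
Reagents that add atoms: none
Why: Swern oxidation (activated-DMSO oxidation) takes the primary alcohol to the aldehyde without over-oxidation and leaves the terminal alkyne alone.

Step 2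
Reactants: 2 pent-4-ynal; 3 3-methylbuta-1,2-diene
Product: 6 (R)-3,3-dimethyloct-1-en-7-yn-4-ol, via prenylborane 4 (not isolated), via borinic ester 5 (not isolated)
Conditions: BH3·SMe2, (+)-α-pinene, THF, 0 °C; 3 (slight excess), −25 °C; 2, Et2O, −78 °C; then NaOH, H2O2, 0 °C → rt
Reagents that add atoms: none
Why: Brown asymmetric allylboration: hydroboration of the allene puts boron on its CH2 terminus, and the prenylborane transfers its tertiary γ-carbon to the aldehyde through a closed chair transition state in which the isopinocampheyl groups leave the Si face open, which forms C3–C4 with the gem-dimethyl group in place and sets C3 as R.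

Step 3
Reactants: 6 (R)-3,3-dimethyloct-1-en-7-yn-4-ol
Product: 7 (R)-4-(tert-butyldimethylsilyloxy)-3,3-dimethyloct-1-en-7-yne
Conditions: TBSOTf, 2,6-lutidine, CH2Cl2, 0 °C
Reagents that add atoms: tert-butyldimethylsilyl triflate, CC(C)(C)[Si](C)(C)OS(=O)(=O)C(F)(F)F
Why: Silylation with the silyl triflate and a hindered pyridine base is the usual answer to a secondary alcohol next to a quaternary carbon, and the ether formed has to last until step 18.

Step 4
Reactants: 7 silyl ether alkyne
Product: 9 methyl (R)-6-(tert-butyldimethylsilyloxy)-7,7-dimethylnon-8-en-2-ynoate, via lithium acetylide 8 (not isolated)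
Conditions: n-BuLi, THF, −78 °C; ClCO2Me, −78 → 0 °C
Reagents that add atoms: methyl chloroformate, COC(=O)Cl
Why: Deprotonation of the terminal alkyne and C-acylation of the acetylide with a chloroformate is the standard preparation of 2-alkynoates and adds C11 at the ester level.

Step 5
Reactants: 9 ynoate
Product: 11 methyl (R,E)-6-(tert-butyldimethylsilyloxy)-2-iodo-3,7,7-trimethylnona-2,8-dienoate, via alkenylcuprate 10 (not isolated)
Conditions: Me2CuLi (from MeLi, CuI), THF, −78 °C; I2, THF, −78 °C
Reagents that add atoms: lithium dimethylcuprate, [Li+].C[Cu-]C; iodine, [I][I]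
Why: Syn carbocupration of the ynoate places the methyl group on C10 and copper on C9 on the same side, the alkenylcuprate holds its geometry at −78 °C in THF, and iodinolysis goes with retention, so that C1 ends up cis to the C11 ester on the tetrasubstituted alkene.

Step 6
Reactants: 11 iodo dienoate
Product: 13 methyl (R,E)-6-(tert-butyldimethylsilyloxy)-9-hydroxy-2-iodo-3,7,7-trimethylnon-2-enoate, via trialkylborane 12 (not isolated)
Conditions: 9-BBN, THF, 0 °C → rt; then NaOH, H2O2, 0 °C
Reagents that add atoms: hydrogen peroxide, OO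
Why: Anti-Markovnikov hydroboration–oxidation with 9-BBN finds the monosubstituted C5=C6 vinyl group as the only reactive alkene, because the tetrasubstituted, electron-poor iodoacrylate is inert and the isopropenyl group is deliberately not yet present.

Step 7
Reactants: 13 primary alcohol
Product: 15 (R,E)-4-(tert-butyldimethylsilyloxy)-8-iodo-9-methoxy-3,3,7-trimethyl-9-oxonon-7-enoic acid, via aldehyde 14 (not isolated)
Conditions: TEMPO (cat.), PhI(OAc)2, MeCN–H2O, rt
Reagents that add atoms: water, O
Why: Oxoammonium (TEMPO) oxidation with PhI(OAc)2 in aqueous acetonitrile carries a primary alcohol through the aldehyde hydrate to the acid under near-neutral conditions that spare the silyl ether, the ester and the alkenyl iodide.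

Step 8
Reactants: 15 iodo acid; 16 isopropenylboronic acid pinacol ester
Product: 17 (4R,7Z)-4-(tert-butyldimethylsilyloxy)-8-(methoxycarbonyl)-3,3,7,9-tetramethyldeca-7,9-dienoic acid
Conditions: Pd(dppf)Cl2 (cat.), K3PO4, THF–H2O, 55 °C; work-up at pH 4
Reagents that add atoms: none
Why: Suzuki–Miyaura coupling of an alkenyl iodide with an alkenylboronate proceeds with retention at both partners, so the C8–C9 bond is made without touching the alkene geometry, and the free acid merely travels as its potassium salt.

Step 9
Reactants: 17 dienoate acid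
Product: 19 (4R,7Z)-4-(tert-butyldimethylsilyloxy)-8-(hydroxymethyl)-3,3,7,9-tetramethyldeca-7,9-dienoic acid, via diisobutylaluminium carboxylate 18 (not isolated)
Conditions: i-Bu2AlH (4 equiv), CH2Cl2, −78 → −40 °C; aq. potassium sodium tartrate, then pH 4
Reagents that add atoms: none
Why: Hydride reduction of an enoate to the allylic alcohol with i-Bu2AlH, in which the first equivalent turns the acid into an aluminium carboxylate that is much less electrophilic than the ester at low temperature, the same basis on which esters are routinely reduced beside carboxylates.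

Step 10
Reactants: 19 hydroxy acid
Product: 21 (5R,8Z)-5-(tert-butyldimethylsilyloxy)-4,4,8-trimethyl-9-(prop-1-en-2-yl)-3,4,5,6,7,10-hexahydro-2H-oxecin-2-one, via mixed anhydride 20 (not isolated)
Conditions: 2-methyl-6-nitrobenzoic anhydride (MNBA), DMAP, toluene, slow addition of 19 (final 1 mM), 40 °C
Reagents that add atoms: none
Why: Shiina macrolactonisation: the mixed anhydride passes its acyl group to DMAP and then to the primary allylic alcohol, slow addition at high dilution suppresses dimer formation, and the Z tetrasubstituted alkene, the gem-dimethyl group and the bulky silyloxy group bend the chain towards closure.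

Step 11
Reactants: 21 ten-membered lactone
Product: 24 (1R,2R,5R)-5-(tert-butyldimethylsilyloxy)-2,6,6-trimethyl-2-(3-methylbuta-1,3-dien-2-yl)cyclohexane-1-carboxylic acid, via silyl ketene acetal 22 (not isolated), via trimethylsilyl ester 23 (not isolated)
Conditions: Me3SiCl, Et3N, then LiN(i-Pr)2, THF, −78 °C (internal quench); toluene, 100 °C; aq. citric acid, THF, rt
Reagents that add atoms: none
Why: LiN(i-Pr)2 removes a C5 proton and the Me3SiCl already present traps the enolate on oxygen as the cyclic ketene acetal 22, whose six atoms C5=C6–O–C11–C9=C10 then undergo a concerted suprafacial [3,3] shift on heating that forms C5–C10, breaks O–C11 and leaves C9=C11 as a methylene next to the isopropenyl group. The closest known reaction type is exactly this one, the Ireland–Claisen rearrangement of macrocyclic allylic lactones to 2-alkenylcycloalkanecarboxylic acids. Ring A (C5–C4–C3–C2–C1–C10) closes by a transannular bond across the ten-membered ring, that is by a four-atom ring contraction in which C6, the ring oxygen, C11 and C9 are pushed out of the ring. C5: because C1 is cis to C11 on the ring alkene, the C4–C1 tether can bridge the two termini only in a boat array (C4 cis to the ring oxygen, the geometry expected from kinetic enolisation in THF) or in a chair array (C4 trans), and both deliver C6 and C9 to the same face of ring A, so the cis relation follows from the alkene geometry fixed in step 5 and is corrected in step 13. C10: it is controlled by C3 through the developing chair of ring A, in which the silyloxy group stays equatorial and the C10 methyl rather than the branched C9 takes the axial site facing the axial C4 methyl, which places the C10 methyl cis to the C3 oxygen as in the target. The step needs O-silylation and rearrangement to outrun loss of the allylic alkoxide from the enolate and needs a single [3,3] pathway, which the internal quench, the crowded C5 (no C-silylation) and the position of the isopropenyl group outside any allyl ester array secure.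

Step 12
Reactants: 24 cis dienyl acid
Product: 26 (3R,5R,10R)-3-(tert-butyldimethylsilyloxy)-11-chlorodrim-8-en-6-one (cis-fused), via acid chloride 25 (not isolated)
Conditions: 1-chloro-N,N,2-trimethylprop-1-en-1-amine, CH2Cl2, 0 °C → rt; SnCl4 (0.3 equiv), CH2Cl2, −78 °C; aq. NaHCO3
Reagents that add atoms: 1-chloro-N,N,2-trimethylprop-1-en-1-amine, CC(C)=C(Cl)N(C)C
Why: Intramolecular Friedel–Crafts-type (Kondakov) acylation of a 1,3-diene: the neutral chloroenamine makes the acid chloride without acid that could protonate the diene, SnCl4 releases the acylium ion, its attack on the unsubstituted terminus C7 is a 6-endo closure (attack on C11 would be a strained 5-endo one), and chloride caps the C8–C9–C11 allyl cation at primary C11, the cis ring fusion following from acid 24.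

Step 13
Reactants: 26 chloro enone
Product: 28 (3R,5S,10R)-3-(tert-butyldimethylsilyloxy)drima-7,9(11)-dien-6-one (trans-fused), via cis-fused dienone 27 (not isolated)
Conditions: DBU (3 equiv), toluene, 80 °C
Reagents that add atoms: none
Why: DBU removes a doubly activated C7 proton and chloride leaves from C11 in a vinylogous E1cB (1,4-) elimination, after which reversible enolisation towards C5 equilibrates the ring fusion to the trans-decalin, where C1 and C4 are both equatorial on ring B whereas either cis conformer keeps a syn-diaxial carbon pair across C4/C10 and adds gauche contacts.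

Step 14
Reactants: 28 trans dienone
Product: 29 (3R,5S,6S,10R)-3-(tert-butyldimethylsilyloxy)drima-7,9(11)-dien-6-ol (6-OH axial, on the face of the C10 methyl)
Conditions: i-Bu2AlH, CH2Cl2, −78 °C; aq. potassium sodium tartrate
Reagents that add atoms: none
Why: 1,2-Reduction of a conjugated ketone with i-Bu2AlH, with hydride arriving on the face away from the axial C4 and C10 methyl groups to give the axial 6-alcohol, a temporary centre (erased in step 17) whose only purpose is to remove the carbonyl that a borane would otherwise attack.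

Step 15
Reactants: 29 dienol
Product: 31 (3R,5S,6S,9R,10S)-3-(tert-butyldimethylsilyloxy)drim-7-ene-6,11-diol, via bis-boryl adduct 30 (not isolated)
Conditions: 9-BBN (3.5 equiv), THF, rt → 50 °C; then NaOH, H2O2, 0 °C → rt
Reagents that add atoms: hydrogen peroxide, OO
Why: Hydroboration–oxidation with 9-BBN chooses the 1,1-disubstituted C9=C11 over the trisubstituted C7=C8, puts boron on C11, and delivers hydrogen to C9 from the face opposite the axial C10 methyl and the axial C6 boryloxy group, which sets C9 as R with the CH2OH group equatorial.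

Step 16
Reactants: 31 diol; 32 umbelliferone
Product: 33 (3R,5S,6S,9R,10S)-3-(tert-butyldimethylsilyloxy)-11-(2-oxo-2H-chromen-7-yloxy)drim-7-en-6-ol
Conditions: PPh3, DIAD, THF, 0 °C → rt
Reagents that add atoms: none
Why: Mitsunobu etherification: the phosphonium reagent engages the primary C11 alcohol rather than the axial C6 alcohol that is flanked by C5 and faces two axial methyl groups, umbelliferone is acidic enough to serve as pronucleophile, and the SN2 displacement at C11 touches no stereocentre.

Step 17
Reactants: 33 allylic alcohol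
Product: 34 (3R,5S,9R,10S)-3-(tert-butyldimethylsilyloxy)-11-(2-oxo-2H-chromen-7-yloxy)drim-7-en-6-one
Conditions: Dess–Martin periodinane, CH2Cl2, rt
Reagents that add atoms: none
Why: Dess–Martin oxidation of the allylic alcohol restores the C6 ketone without base, so that the γ-proton at C9 stays in place and the aryloxide is not expelled.

Step 18
Reactants: 34 silyl ether enone
Product: 35 (3R,5S,9R,10S)-3-hydroxy-11-(2-oxo-2H-chromen-7-yloxy)drim-7-en-6-one
Conditions: HF·pyridine, THF, 0 °C → rt
Reagents that add atoms: none
Why: Fluoride-mediated desilylation under acidic buffering removes the hindered silyl ether while avoiding basic fluoride sources that could start the vinylogous β-elimination of umbelliferone or open the coumarin.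

Step 19
Reactants: 35 hydroxy enone
Product: 36 (3R,5S,9R,10S)-3-acetoxy-11-(2-oxo-2H-chromen-7-yloxy)drim-7-en-6-one (CNP0363962.1)
Conditions: Ac2O, pyridine, DMAP (cat.), CH2Cl2, rt
Reagents that add atoms: acetic anhydride, CC(=O)OC(C)=O
Why: DMAP-catalysed acetylation of the equatorial C3 alcohol is a mild acyl transfer that leaves the enone, the ether and the four stereocentres unchanged.

**Compound list**
1 | pent-4-yn-1-ol | C#CCCCO | starting material
2 | pent-4-ynal | C#CCCC=O | intermediate
3 | 3-methylbuta-1,2-diene | CC(C)=C=C | starting material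
4 | (3-methylbut-2-en-1-yl)bis(isopinocampheyl)borane, Ipc groups from (+)-α-pinene | CC(C)=CCB([C@@H]1C[C@@H]2C[C@H]([C@H]1C)C2(C)C)[C@@H]1C[C@@H]2C[C@H]([C@H]1C)C2(C)C | intermediate
5 | bis(isopinocampheyl)borinic ester of alcohol 6 | C=CC(C)(C)[C@H](OB([C@@H]1C[C@@H]2C[C@H]([C@H]1C)C2(C)C)[C@@H]1C[C@@H]2C[C@H]([C@H]1C)C2(C)C)CCC#C | intermediate
6 | (R)-3,3-dimethyloct-1-en-7-yn-4-ol | C=CC(C)(C)[C@H](O)CCC#C | intermediate
7 | (R)-4-(tert-butyldimethylsilyloxy)-3,3-dimethyloct-1-en-7-yne | C=CC(C)(C)[C@H](O[Si](C)(C)C(C)(C)C)CCC#C | intermediate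
8 | lithium acetylide of 7 | C=CC(C)(C)[C@H](O[Si](C)(C)C(C)(C)C)CCC#C[Li] | intermediate
9 | methyl (R)-6-(tert-butyldimethylsilyloxy)-7,7-dimethylnon-8-en-2-ynoate | C=CC(C)(C)[C@H](O[Si](C)(C)C(C)(C)C)CCC#CC(=O)OC | intermediate
10 | lithium alkenyl(methyl)cuprate, copper on C9 cis to the new C10 methyl | C=CC(C)(C)[C@H](O[Si](C)(C)C(C)(C)C)CC/C(C)=C(/[Cu-]C)C(=O)OC.[Li+] | intermediate
11 | methyl (R,E)-6-(tert-butyldimethylsilyloxy)-2-iodo-3,7,7-trimethylnona-2,8-dienoate | C=CC(C)(C)[C@H](O[Si](C)(C)C(C)(C)C)CC/C(C)=C(/I)C(=O)OC | intermediate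
12 | B-alkyl-9-borabicyclo[3.3.1]nonane from 11 (boron on C6) | C1CC2CCCC(C1)B2CCC(C)(C)[C@H](O[Si](C)(C)C(C)(C)C)CC/C(C)=C(/I)C(=O)OC | intermediate
13 | methyl (R,E)-6-(tert-butyldimethylsilyloxy)-9-hydroxy-2-iodo-3,7,7-trimethylnon-2-enoate | OCCC(C)(C)[C@H](O[Si](C)(C)C(C)(C)C)CC/C(C)=C(/I)C(=O)OC | intermediate
14 | methyl (R,E)-6-(tert-butyldimethylsilyloxy)-2-iodo-3,7,7-trimethyl-9-oxonon-2-enoate | O=CCC(C)(C)[C@H](O[Si](C)(C)C(C)(C)C)CC/C(C)=C(/I)C(=O)OC | intermediate
15 | (R,E)-4-(tert-butyldimethylsilyloxy)-8-iodo-9-methoxy-3,3,7-trimethyl-9-oxonon-7-enoic acid | OC(=O)CC(C)(C)[C@H](O[Si](C)(C)C(C)(C)C)CC/C(C)=C(/I)C(=O)OC | intermediate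
16 | 4,4,5,5-tetramethyl-2-(prop-1-en-2-yl)-1,3,2-dioxaborolane | CC(=C)B1OC(C)(C)C(C)(C)O1 | starting material
17 | (4R,7Z)-4-(tert-butyldimethylsilyloxy)-8-(methoxycarbonyl)-3,3,7,9-tetramethyldeca-7,9-dienoic acid | OC(=O)CC(C)(C)[C@H](O[Si](C)(C)C(C)(C)C)CC/C(C)=C(/C(C)=C)C(=O)OC | intermediate
18 | diisobutylaluminium carboxylate of 17 | CC(C)C[Al](CC(C)C)OC(=O)CC(C)(C)[C@H](O[Si](C)(C)C(C)(C)C)CC/C(C)=C(/C(C)=C)C(=O)OC | intermediate
19 | (4R,7Z)-4-(tert-butyldimethylsilyloxy)-8-(hydroxymethyl)-3,3,7,9-tetramethyldeca-7,9-dienoic acid | OC(=O)CC(C)(C)[C@H](O[Si](C)(C)C(C)(C)C)CC/C(C)=C(/C(C)=C)CO | intermediate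
20 | mixed anhydride of 19 and 2-methyl-6-nitrobenzoic acid | Cc1cccc([N+](=O)[O-])c1C(=O)OC(=O)CC(C)(C)[C@H](O[Si](C)(C)C(C)(C)C)CC/C(C)=C(/C(C)=C)CO | intermediate
21 | (5R,8Z)-5-(tert-butyldimethylsilyloxy)-4,4,8-trimethyl-9-(prop-1-en-2-yl)-3,4,5,6,7,10-hexahydro-2H-oxecin-2-one | O=C1CC(C)(C)[C@H](O[Si](C)(C)C(C)(C)C)CC/C(C)=C(/C(C)=C)CO1 | intermediate
22 | trimethylsilyl ketene acetal of 21 (C5=C6, E; C4 cis to the ring oxygen) | C[Si](C)(C)O/C1=C/C(C)(C)[C@H](O[Si](C)(C)C(C)(C)C)CC/C(C)=C(/C(C)=C)CO1 | intermediate
23 | trimethylsilyl ester of 24 | CC(C)(C)[Si](C)(C)O[C@@H]1CC[C@@](C)(C(=C)C(C)=C)[C@@H](C(=O)O[Si](C)(C)C)C1(C)C | intermediate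
24 | (1R,2R,5R)-5-(tert-butyldimethylsilyloxy)-2,6,6-trimethyl-2-(3-methylbuta-1,3-dien-2-yl)cyclohexane-1-carboxylic acid (CO2H and dienyl cis; silyloxy cis to the C2 methyl) | CC(C)(C)[Si](C)(C)O[C@@H]1CC[C@@](C)(C(=C)C(C)=C)[C@@H](C(=O)O)C1(C)C | intermediate
25 | acid chloride of 24 | CC(C)(C)[Si](C)(C)O[C@@H]1CC[C@@](C)(C(=C)C(C)=C)[C@@H](C(=O)Cl)C1(C)C | intermediate
26 | (3R,5R,10R)-3-(tert-butyldimethylsilyloxy)-11-chlorodrim-8-en-6-one, cis-fused | CC(C)(C)[Si](C)(C)O[C@@H]1CC[C@@]2(C)C(CCl)=C(C)CC(=O)[C@H]2C1(C)C | intermediate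
27 | (3R,5R,10R)-3-(tert-butyldimethylsilyloxy)drima-7,9(11)-dien-6-one, cis-fused | CC(C)(C)[Si](C)(C)O[C@@H]1CC[C@@]2(C)C(=C)C(C)=CC(=O)[C@H]2C1(C)C | intermediate
28 | (3R,5S,10R)-3-(tert-butyldimethylsilyloxy)drima-7,9(11)-dien-6-one, trans-fused | CC(C)(C)[Si](C)(C)O[C@@H]1CC[C@@]2(C)C(=C)C(C)=CC(=O)[C@@H]2C1(C)C | intermediate
29 | (3R,5S,6S,10R)-3-(tert-butyldimethylsilyloxy)drima-7,9(11)-dien-6-ol | CC(C)(C)[Si](C)(C)O[C@@H]1CC[C@@]2(C)C(=C)C(C)=C[C@H](O)[C@@H]2C1(C)C | intermediate
30 | C11-boryl, C6-O-boryl bis(9-BBN) adduct of 29 | CC(C)(C)[Si](C)(C)O[C@@H]1CC[C@@]2(C)[C@H](CB3C4CCCC3CCC4)C(C)=C[C@H](OB3C4CCCC3CCC4)[C@@H]2C1(C)C | intermediate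
31 | (3R,5S,6S,9R,10S)-3-(tert-butyldimethylsilyloxy)drim-7-ene-6,11-diol | CC(C)(C)[Si](C)(C)O[C@@H]1CC[C@@]2(C)[C@H](CO)C(C)=C[C@H](O)[C@@H]2C1(C)C | intermediate
32 | umbelliferone (7-hydroxy-2H-chromen-2-one) | O=c1ccc2ccc(O)cc2o1 | starting material
33 | (3R,5S,6S,9R,10S)-3-(tert-butyldimethylsilyloxy)-11-(2-oxo-2H-chromen-7-yloxy)drim-7-en-6-ol | CC(C)(C)[Si](C)(C)O[C@@H]1CC[C@@]2(C)[C@H](COc3ccc4ccc(=O)oc4c3)C(C)=C[C@H](O)[C@@H]2C1(C)C | intermediate
34 | (3R,5S,9R,10S)-3-(tert-butyldimethylsilyloxy)-11-(2-oxo-2H-chromen-7-yloxy)drim-7-en-6-one | CC(C)(C)[Si](C)(C)O[C@@H]1CC[C@@]2(C)[C@H](COc3ccc4ccc(=O)oc4c3)C(C)=CC(=O)[C@@H]2C1(C)C | intermediate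
35 | (3R,5S,9R,10S)-3-hydroxy-11-(2-oxo-2H-chromen-7-yloxy)drim-7-en-6-one | O[C@@H]1CC[C@@]2(C)[C@H](COc3ccc4ccc(=O)oc4c3)C(C)=CC(=O)[C@@H]2C1(C)C | intermediate
36 | (3R,5S,9R,10S)-3-acetoxy-11-(2-oxo-2H-chromen-7-yloxy)drim-7-en-6-one (trans-decalin; OAc, C10 methyl and C9 CH2OAr on one face, H5 and H9 on the other) | CC(=O)O[C@@H]1CC[C@@]2(C)[C@H](COc3ccc4ccc(=O)oc4c3)C(C)=CC(=O)[C@@H]2C1(C)C | target

Total step count: 19. Longest linear sequence: 19 steps (1 to 36).

**Steps most likely to fail**

Step 11.
- What may go wrong: enolisation at the neopentyl C5 may be slow, and the enolate may lose the allylic alkoxide before it is silylated. The shift has to join a carbon flanked by C4 to a fully substituted alkene terminus. Leakage through the array with C9 axial would erode the induction from C3 to C10.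
- Fallback: it sets out from hydroxy acid 19 and comes back at acid 24, keeping the C5–C10 disconnection but giving up the medium ring. The allylic alcohol is converted into the chloride (MsCl, LiCl, 2,4,6-collidine, DMF, 0 °C; any anhydride formed at the acid is hydrolysed on work-up). This gives (4R,7Z)-8-(chloromethyl)-4-(tert-butyldimethylsilyloxy)-3,3,7,9-tetramethyldeca-7,9-dienoic acid F1. Two equivalents of LiN(i-Pr)2 in THF–DMPU then generate the carboxylate enolate. Its C5 attacks C10 in an intramolecular SN2′ displacement, with the six-membered ring preferred over the eight-membered ring of direct SN2. A simple chair-like closure with the silyloxy group equatorial gives the same C9=C11 methylene and acid 24.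

Step 10.
- What may go wrong: intermolecular acyl transfer (dimer and oligomer formation) may outrun closure of the strained ten-membered ring, and the β-quaternary acid slows acyl transfer further.
- Fallback: it sets out from 19 and comes back at lactone 21, and no compound outside the list is made (F0). A Mitsunobu macrolactonisation (PPh3, DIAD, toluene, high dilution) activates the allylic alcohol instead of the acid. The ring is then closed by forming the C11–O bond through carboxylate attack on an alkoxyphosphonium ion, rather than the C6–O bond by acyl transfer, and the hindered acid only has to act as a small nucleophile.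

Step 12.
- What may go wrong: the diene may be protonated or attacked by cations, the carboxyl oxygen may capture the allyl cation, the silyl ether may be lost to the Lewis acid, or the cation may be quenched non-selectively.
- Fallback: it sets out from acid chloride 25 and comes back at cis-fused dienone 27, replacing cationic chemistry by metathesis. Stille acylation with Bu3SnCH=CH2 (Pd2(dba)3, tri(2-furyl)phosphine, THF, 50 °C) gives 1-[(1R,2R,5R)-5-(tert-butyldimethylsilyloxy)-2,6,6-trimethyl-2-(3-methylbuta-1,3-dien-2-yl)cyclohexyl]prop-2-en-1-one F2. Ring-closing metathesis with the second-generation Hoveyda–Grubbs catalyst (toluene, 80 °C) joins the enone vinyl group to the isopropenyl alkene, which is more accessible than C9=C11 beside the quaternary C10. This forms C7=C8 of ring B directly and gives 27, which is equilibrated with DBU as in step 13 to 28.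

**Further compounds**
F1 | step 11 | (4R,7Z)-8-(chloromethyl)-4-(tert-butyldimethylsilyloxy)-3,3,7,9-tetramethyldeca-7,9-dienoic acid | OC(=O)CC(C)(C)[C@H](O[Si](C)(C)C(C)(C)C)CC/C(C)=C(/C(C)=C)CCl
F0 | step 10 | none | none
F2 | step 12 | 1-[(1R,2R,5R)-5-(tert-butyldimethylsilyloxy)-2,6,6-trimethyl-2-(3-methylbuta-1,3-dien-2-yl)cyclohexyl]prop-2-en-1-one | CC(C)(C)[Si](C)(C)O[C@@H]1CC[C@@](C)(C(=C)C(C)=C)[C@@H](C(=O)C=C)C1(C)C
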